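Everything rests on opening the three-membered ring O8–C8–C9 across C8–C9 and C9–O8. C9 is a bare CH2, whereas C8 is fully substituted (aryl ring, C10H2 ester arm, O8), so the oxirane maps onto CH2 transfer from a sulfoxonium ylide to an aryl ketone. Under a chiral lanthanum–lithium binaphthoxide catalyst this single operation should close the ring, form two bonds and set C8, the only stereocentre, with the C10 isovalerate already in place. The substrate is a phenacyl isovalerate whose ortho phenol is masked as a TIPS ether, reached in four steps from 4-methoxy-3-methylphenol; one fluoride-triggered silyl-to-tigloyl exchange then gives the target.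

Key step: step 5

Remarks
- Atom labels: C8 = quaternary oxirane carbon, C9 = oxirane CH2, O8 = oxirane oxygen, C10 = CH2 carrying the isovalerate. C8 of the target is R (O8 > C10 > C9 > aryl).
- The sense of induction of LaLi3(binaphthoxide)3 is mapped only for aryl methyl ketones. The route is written with whichever ligand enantiomer delivers CH2 to the Re face of C8; that enantiomer is to be found in a pilot run.
- The ylide is made from the sulfoxonium chloride so that NaCl can be filtered off and no soluble halide reaches the lanthanum–lithium catalyst.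

Step 1
Reactants: 1 4-methoxy-3-methylphenol
Product: 3 1-(2-hydroxy-5-methoxy-4-methylphenyl)ethan-1-one, via 4-methoxy-3-methylphenyl acetate 2 (not isolated)
Conditions: Ac2O, BF3·OEt2 (neat), 0 → 90 °C; aq. NaOAc work-up
Reagents that add atoms: acetic anhydride, CC(=O)OC(C)=O
Why: O-acetylation followed by a boron trifluoride-promoted Fries rearrangement; the position para to the phenol oxygen carries OMe, so the acyl group must go ortho, and of the two ortho sites the one not flanked by the methyl group is open, while BF3 leaves the aryl methyl ether intact.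

Step 2
Reactants: 3 1-(2-hydroxy-5-methoxy-4-methylphenyl)ethan-1-one
Product: 4 1-[5-methoxy-4-methyl-2-(triisopropylsilyloxy)phenyl]ethan-1-one
Conditions: i-Pr3SiCl, imidazole, DMF, 40 °C
Reagents that add atoms: chlorotriisopropylsilane, CC(C)[Si](Cl)(C(C)C)C(C)C
Why: imidazole-mediated silyl ether formation on a phenol, warmed to overcome the hydrogen bond to the ketone; the bulky TIPS group is chosen because it must later withstand a carboxylate, the ylide and a neighbouring alkoxide without cleavage or migration.

Step 3
Reactants: 4 1-[5-methoxy-4-methyl-2-(triisopropylsilyloxy)phenyl]ethan-1-one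
Product: 6 2-bromo-1-[5-methoxy-4-methyl-2-(triisopropylsilyloxy)phenyl]ethan-1-one, via silyl enol ether 5 (not isolated)
Conditions: Me3SiOTf, Et3N, CH2Cl2, 0 °C; evaporate; NBS, THF, −78 → 0 °C
Reagents that add atoms: N-bromosuccinimide, O=C1CCC(=O)N1Br; trimethylsilyl triflate, C[Si](C)(C)OS(=O)(=O)C(F)(F)F (its silicon is carried only as far as 5)
Why: soft enolisation to the enol silane and electrophilic bromination at its terminal carbon (α-bromination of a ketone through its silyl enol ether); the enol silane outruns the electron-rich ring for NBS, and the product, no longer an enol, is not brominated again.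

Step 4
Reactants: 6 2-bromo-1-[5-methoxy-4-methyl-2-(triisopropylsilyloxy)phenyl]ethan-1-one; 7 isovaleric acid
Product: 8 2-[5-methoxy-4-methyl-2-(triisopropylsilyloxy)phenyl]-2-oxoethyl 3-methylbutanoate
Conditions: i-Pr2NEt, MeCN, rt
Reagents that add atoms: none
Why: SN2 displacement of a carbonyl-activated primary bromide by a carboxylate (phenacyl ester formation), which runs at room temperature; the mild ammonium carboxylate in acetonitrile leaves the aryl silyl ether alone.

Step 5
Reactants: 8 2-[5-methoxy-4-methyl-2-(triisopropylsilyloxy)phenyl]-2-oxoethyl 3-methylbutanoate; 9 trimethylsulfoxonium chloride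
Product: 12 [(2R)-2-[5-methoxy-4-methyl-2-(triisopropylsilyloxy)phenyl]oxiran-2-yl]methyl 3-methylbutanoate, via dimethylsulfoxonium methylide 10 (not isolated), via sulfoxonium betaine 11 (not isolated)
Conditions: 9, NaH, THF, reflux, then filtration (salt-free solution of 10); 8, LaLi3(binaphthoxide)3 (5–10 mol%, the enantiomer that gives the R oxirane), (2,4,6-(MeO)3C6H2)3P=O (same loading), 5 Å MS, THF, rt, slow addition of 10 (1.2 equiv)
Reagents that add atoms: none
Why: Proposed new method: the ylide carbon of 10 adds to the lanthanum-bound C8 carbonyl of 8 to give betaine 11 (C8–C9 bond), and the C8 alkoxide then expels dimethyl sulfoxide from C9 (C9–O8 bond) in a 3-exo-tet closure that forms the oxirane; the closest known reaction type is the LaLi3(binaphthoxide)3/triarylphosphine oxide-catalysed asymmetric Corey–Chaykovsky epoxidation of aryl methyl ketones, which is here stretched to an α-acyloxy ketone bearing an ortho-siloxy aryl group. The trivalent lanthanum centre serves as Lewis acid for the ketone while a lithium binaphthoxide arm, opened up by the phosphine oxide, carries the ylide, so both partners meet inside one chiral assembly. The new stereocentre C8 is controlled by the binaphthoxide configuration, which has to send CH2 to the Re face of the carbonyl (O > C10 > aryl) to give the R oxirane. The step needs the ketone to win over the isovalerate carbonyl and over deprotonation at C10, and ring closure to win over silyl or acyl shift to the C8 alkoxide; the α-acyloxy group makes the ketone the most electrophilic site, the stabilised ylide is weakly basic and is dosed slowly, and the bulky TIPS group migrates reluctantly. Face discrimination is secured by the contrast between the twisted ortho-substituted aryl ring and the slim CH2O-acyl arm, whose ester oxygen offers lanthanum a second binding point.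

Step 6
Reactants: 12 [(2R)-2-[5-methoxy-4-methyl-2-(triisopropylsilyloxy)phenyl]oxiran-2-yl]methyl 3-methylbutanoate; 13 tiglic anhydride
Product: 15 2-[(2R)-2-[(3-methylbutanoyloxy)methyl]oxiran-2-yl]-4-methoxy-5-methylphenyl (2E)-2-methylbut-2-enoate, via tetrabutylammonium phenoxide 14 (not isolated)
Conditions: 13 (3 equiv), Bu4NF (1.1 equiv, added slowly), THF, −20 → 0 °C; pH 7 work-up, Et3N-deactivated silica
Reagents that add atoms: none
Why: fluoride attacks silicon (strong Si–F bond) and the phenoxide 14 it frees is acylated at once by the anhydride already in solution (desilylative acylation of an aryl silyl ether), so it has no lifetime to open the oxirane at C9 or to take over the isovaleryl group; fluoride diverted by the anhydride only makes tigloyl fluoride, which acylates as well, and neither C8 nor the E alkene (the stable isomer) is touched.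

Compound list
1 | 4-methoxy-3-methylphenol | COc1ccc(O)cc1C | starting material
2 | 4-methoxy-3-methylphenyl acetate | COc1ccc(OC(C)=O)cc1C | intermediate
3 | 1-(2-hydroxy-5-methoxy-4-methylphenyl)ethan-1-one | CC(=O)c1cc(OC)c(C)cc1O | intermediate
4 | 1-[5-methoxy-4-methyl-2-(triisopropylsilyloxy)phenyl]ethan-1-one | CC(=O)c1cc(OC)c(C)cc1O[Si](C(C)C)(C(C)C)C(C)C | intermediate
5 | triisopropyl{4-methoxy-5-methyl-2-[1-(trimethylsilyloxy)ethenyl]phenoxy}silane (silyl enol ether) | C=C(O[Si](C)(C)C)c1cc(OC)c(C)cc1O[Si](C(C)C)(C(C)C)C(C)C | intermediate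
6 | 2-bromo-1-[5-methoxy-4-methyl-2-(triisopropylsilyloxy)phenyl]ethan-1-one | BrCC(=O)c1cc(OC)c(C)cc1O[Si](C(C)C)(C(C)C)C(C)C | intermediate
7 | isovaleric acid (3-methylbutanoic acid) | CC(C)CC(=O)O | starting material
8 | 2-[5-methoxy-4-methyl-2-(triisopropylsilyloxy)phenyl]-2-oxoethyl 3-methylbutanoate | CC(C)CC(=O)OCC(=O)c1cc(OC)c(C)cc1O[Si](C(C)C)(C(C)C)C(C)C | intermediate
9 | trimethylsulfoxonium chloride | C[S+](C)(C)=O.[Cl-] | starting material
10 | dimethylsulfoxonium methylide | C[S+](C)(=O)[CH2-] | intermediate
11 | (2S)-3-(dimethyloxosulfonio)-2-[5-methoxy-4-methyl-2-(triisopropylsilyloxy)phenyl]-2-oxidopropyl 3-methylbutanoate (sulfoxonium betaine) | CC(C)[Si](C(C)C)(C(C)C)Oc1cc(C)c(OC)cc1[C@]([O-])(COC(=O)CC(C)C)C[S+](C)(C)=O | intermediate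
12 | [(2R)-2-[5-methoxy-4-methyl-2-(triisopropylsilyloxy)phenyl]oxiran-2-yl]methyl 3-methylbutanoate | CC(C)[Si](C(C)C)(C(C)C)Oc1cc(C)c(OC)cc1[C@]1(COC(=O)CC(C)C)CO1 | intermediate
13 | tiglic anhydride, (2E)-2-methylbut-2-enoic anhydride | C/C=C(\C)C(=O)OC(=O)/C(C)=C/C | starting material
14 | tetrabutylammonium 2-[(2R)-2-[(3-methylbutanoyloxy)methyl]oxiran-2-yl]-4-methoxy-5-methylphenoxide | CCCC[N+](CCCC)(CCCC)CCCC.[O-]c1cc(C)c(OC)cc1[C@]1(COC(=O)CC(C)C)CO1 | intermediate
15 | 2-[(2R)-2-[(3-methylbutanoyloxy)methyl]oxiran-2-yl]-4-methoxy-5-methylphenyl (2E)-2-methylbut-2-enoate | C/C=C(\C)C(=O)Oc1cc(C)c(OC)cc1[C@]1(COC(=O)CC(C)C)CO1 | target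

Total step count: 6
Longest linear sequence: 6 steps (1 → 3 → 4 → 6 → 8 → 12 → 15)

Steps most likely to fail

Step 5 (bears the label). What may go wrong:
- Weak face selection, because the catalyst meets a ketone class outside its mapped scope.
- Deprotonation at C10 by the ylide, with acyl shift through the enediolate.
- Silyl transfer from the phenol oxygen to the C8 alkoxide of 11, after which the freed phenoxide closes onto C9.

Fallback, known chemistry only, from 8 back to 12:
- Wittig methylenation of the C8 carbonyl of 8 (Ph3PCH3Br, KOt-Bu, THF, 0 °C) should give 2-[5-methoxy-4-methyl-2-(triisopropylsilyloxy)phenyl]prop-2-en-1-yl 3-methylbutanoate F1.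
- Reduction of the ester with i-Bu2AlH (CH2Cl2, −78 °C) should free 2-[5-methoxy-4-methyl-2-(triisopropylsilyloxy)phenyl]prop-2-en-1-ol F2.
- Sharpless asymmetric epoxidation of this 2-substituted allylic alcohol (Ti(OiPr)4, L-(+)-diisopropyl tartrate, t-BuOOH, 4 Å MS, CH2Cl2, −20 °C) should give [(2S)-2-[5-methoxy-4-methyl-2-(triisopropylsilyloxy)phenyl]oxiran-2-yl]methanol F3. The titanium-bound hydroxyl directs oxygen delivery, and L-tartrate is expected to give the 2S glycidol, which has the same spatial arrangement as R-configured 12.
- After quenching the excess hydroperoxide with P(OMe)3, isovaleryl chloride and Et3N are added at −20 °C, so the sensitive glycidol is acylated without isolation and the route is rejoined at 12.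

Step 6. What may go wrong:
- Intramolecular opening of the oxirane at C9 by the phenoxide (dihydrobenzofuranol formation).
- Transfer of the isovaleryl group from C10 to the phenoxide, either one faster than tigloylation.

Fallback, from 8 to 15:
- The silyl-to-tigloyl exchange is moved ahead of the oxirane. Treating 8 with Bu4NF and tiglic anhydride 13 (THF, −20 °C) should give 4-methoxy-5-methyl-2-[2-(3-methylbutanoyloxy)acetyl]phenyl (2E)-2-methylbut-2-enoate F4.
- The lanthanum-catalysed methylene transfer of step 5 is then run on F4 with ylide 10 as the limiting reagent. It passes through the betaine (2S)-3-(dimethyloxosulfonio)-2-{5-methoxy-4-methyl-2-[(2E)-2-methylbut-2-enoyloxy]phenyl}-2-oxidopropyl 3-methylbutanoate F5 and ends directly at 15, so no step follows the epoxidation.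
- The price is that the ylide meets an aryl enoate. The α-branched, β-substituted tiglate is a poor conjugate acceptor and a hindered acyl donor, so the α-acyloxy ketone is expected to react first.

Step 3. What may go wrong:
- Electrophilic bromination of the electron-rich ring instead of the enol silane.
- Hydrolysis of the enol silane back to 4 before NBS is added.

Fallback, from 4 to 8, avoiding the bromide:
- The same enol silane 5 is oxidised under Rubottom conditions (mCPBA, NaHCO3, CH2Cl2, 0 °C) to 1-[5-methoxy-4-methyl-2-(triisopropylsilyloxy)phenyl]-2-(trimethylsilyloxy)ethan-1-one F6.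
- Citric acid work-up should desilylate it to 2-hydroxy-1-[5-methoxy-4-methyl-2-(triisopropylsilyloxy)phenyl]ethan-1-one F7.
- Steglich esterification with isovaleric acid 7 (EDC·HCl, DMAP, CH2Cl2, rt) rejoins the route at 8.

Further compounds
F1 | step 5 | 2-[5-methoxy-4-methyl-2-(triisopropylsilyloxy)phenyl]prop-2-en-1-yl 3-methylbutanoate | C=C(COC(=O)CC(C)C)c1cc(OC)c(C)cc1O[Si](C(C)C)(C(C)C)C(C)C
F2 | step 5 | 2-[5-methoxy-4-methyl-2-(triisopropylsilyloxy)phenyl]prop-2-en-1-ol | C=C(CO)c1cc(OC)c(C)cc1O[Si](C(C)C)(C(C)C)C(C)C
F3 | step 5 | [(2S)-2-[5-methoxy-4-methyl-2-(triisopropylsilyloxy)phenyl]oxiran-2-yl]methanol | CC(C)[Si](C(C)C)(C(C)C)Oc1cc(C)c(OC)cc1[C@]1(CO)CO1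
F4 | step 6 | 4-methoxy-5-methyl-2-[2-(3-methylbutanoyloxy)acetyl]phenyl (2E)-2-methylbut-2-enoate | C/C=C(\C)C(=O)Oc1cc(C)c(OC)cc1C(=O)COC(=O)CC(C)C
F5 | step 6 | (2S)-3-(dimethyloxosulfonio)-2-{5-methoxy-4-methyl-2-[(2E)-2-methylbut-2-enoyloxy]phenyl}-2-oxidopropyl 3-methylbutanoate | C/C=C(\C)C(=O)Oc1cc(C)c(OC)cc1[C@]([O-])(COC(=O)CC(C)C)C[S+](C)(C)=O
F6 | step 3 | 1-[5-methoxy-4-methyl-2-(triisopropylsilyloxy)phenyl]-2-(trimethylsilyloxy)ethan-1-one | C[Si](C)(C)OCC(=O)c1cc(OC)c(C)cc1O[Si](C(C)C)(C(C)C)C(C)C
F7 | step 3 | 2-hydroxy-1-[5-methoxy-4-methyl-2-(triisopropylsilyloxy)phenyl]ethan-1-one | OCC(=O)c1cc(OC)c(C)cc1O[Si](C(C)C)(C(C)C)C(C)C
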